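**Retrosynthetic overview**

Benzofuran numbering of the target: O1, C2 (S, bearing CMe2OH), C3 (CH2), C3a, C4 (OH), C5 (prenyl), C6 (OH), C7 (acyl), C7a.
1. The C5–prenyl bond is cut last (C-alkylation of the free acylphloroglucinol). The C7–C(=O) bond goes back to a C7 aryllithium (from the C7 bromide) and a Weinreb amide. CMe2OH goes back to a C2 methyl ester.
2. The strategy rests on C2 of the dihydrofuran ring lying between the aryl ether oxygen O1 and the benzylic methylene C3. C2 is therefore brought in as the single carbon of an ester-stabilised chiral sulfonium ylide, which forms C3–C2 and O1–C2 in a (4+1) annulation with the o-quinone methide released from an N-methylated phloroglucinol Mannich base.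
3. Ring order: the phloroglucinol ring and the anisyl ring are bought; the dihydrofuran ring is the only ring closed (step 7).

Key step: step 7

Assumption: the sense of induction by the thiolanium group cannot be assigned in advance; the enantiomer of the thiolane is chosen so that it delivers the (S)-ester, and either one is reached from the corresponding hexane-2,5-diol through the same steps.

**Route**

Step 1
Reactants: 1 phloroglucinol
Product: 2 3,5-bis(benzyloxy)phenol
Conditions: BnBr (2.0 equiv), K2CO3, DMF, 0 °C → rt; chromatography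
Reagents that add atoms: benzyl bromide, BrCc1ccccc1
Why: Williamson O-benzylation of the triphenol under mild carbonate conditions should give a statistical mixture from which the dibenzyl ether is separated from the mono- and tribenzyl ethers; no stereocentre is formed.

Step 2
Reactants: 2 3,5-bis(benzyloxy)phenol
Product: 3 3,5-bis(benzyloxy)-2-[(dimethylamino)methyl]phenol
Conditions: Me2N=CH2+ I− (1.05 equiv), K2CO3, CH2Cl2, rt
Reagents that add atoms: N,N-dimethylmethylideneammonium iodide (Eschenmoser's salt), C=[N+](C)C.[I-]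
Why: Phenol Mannich aminomethylation with the preformed iminium salt; the potassium phenoxide ion pair in a non-polar solvent should deliver the electrophile to the ortho carbon (C2 and C6 are equivalent), and one equivalent of reagent limits double aminomethylation.

Step 3
Reactants: 3 3,5-bis(benzyloxy)-2-[(dimethylamino)methyl]phenol
Product: 4 1-[2,4-bis(benzyloxy)-6-hydroxyphenyl]-N,N,N-trimethylmethanaminium iodide
Conditions: MeI (3 equiv), acetone/Et2O, 0 °C → rt, dark; salt filtered and washed
Reagents that add atoms: iodomethane, CI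
Why: Menshutkin N-alkylation of the tertiary amine is far faster than O-methylation of the un-ionised phenol and should give a crystalline salt that is filtered free of excess iodomethane and carries trimethylamine as a good leaving group for mild release of the quinone methide.

Step 4
Reactants: 5 hexane-2,5-diol (C2-symmetric, one enantiomer)
Product: 6 hexane-2,5-diyl dimethanesulfonate (C2-symmetric)
Conditions: MsCl (2.4 equiv), Et3N, CH2Cl2, 0 °C
Reagents that add atoms: methanesulfonyl chloride, CS(=O)(=O)Cl
Why: Sulfonylation of both secondary alcohols forms only O–S bonds, so both carbinol carbons keep their configuration.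

Step 5
Reactants: 6 hexane-2,5-diyl dimethanesulfonate (C2-symmetric)
Product: 7 trans-2,5-dimethylthiolane
Conditions: Na2S·9H2O, EtOH, rt → 40 °C; careful distillation
Reagents that add atoms: sodium sulfide, [Na+].[Na+].[S-2]
Why: Double SN2 thioetherification, the second a 5-exo-tet ring closure, inverts both carbinol carbons, so the C2-symmetric dimesylate should give the trans thiolane.

Step 6
Reactants: 7 trans-2,5-dimethylthiolane; 8 methyl bromoacetate
Product: 9 trans-1-(2-methoxy-2-oxoethyl)-2,5-dimethylthiolan-1-ium bromide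
Conditions: acetone, rt, 48 h; salt collected by filtration
Reagents that add atoms: none
Why: SN2 S-alkylation of the sulfide by the reactive α-bromo ester; the two lone pairs on sulfur of the C2-symmetric thiolane are homotopic, so a single sulfonium salt should form.

Step 7
Reactants: 4 1-[2,4-bis(benzyloxy)-6-hydroxyphenyl]-N,N,N-trimethylmethanaminium iodide; 9 trans-1-(2-methoxy-2-oxoethyl)-2,5-dimethylthiolan-1-ium bromide, using the enantiomer that gives (S)-13
Product: 13 methyl (2S)-4,6-bis(benzyloxy)-2,3-dihydro-1-benzofuran-2-carboxylate, via thiolanium ylide 10 (not isolated), via o-quinone methide 11 (not isolated), via phenoxide–sulfonium betaine 12 (not isolated)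
Conditions: 9 (1.3 equiv), Cs2CO3 (3 equiv), CH2Cl2/MeCN, −20 °C → rt
Reagents that add atoms: none
Why: Proposed new method: Cs2CO3 ionises the phenol of 4, which expels trimethylamine to give the electron-rich o-quinone methide 11, and deprotonates 9 to ylide 10; the ylide carbon adds 1,4 to the exocyclic methylene (C3–C2 bond) to give betaine 12, whose phenoxide then displaces the thiolane in an SN2 reaction with inversion (O1–C2 bond). The closest known reaction type is the formal (4+1) annulation of o-quinone methides with stabilised sulfonium ylides to 2-substituted 2,3-dihydrobenzofurans; new here is that a stoichiometric C2-symmetric sulfonium group has to control a lone C2 stereocentre at an unsubstituted methide terminus. The dihydrofuran ring closes by 5-exo-tet O-alkylation. C2 is controlled by the thiolanium group: the C–H between sulfonium and ester in 12 is acidic, so the two epimers interconvert through the ylide and the trans-2,5-dimethyl groups should make one of the two diastereomeric displacement transition states lower (Curtin–Hammett), the (R)-betaine leading to the (S)-ester. Regioselectivity is needed and is secured by the ortho-Mannich position, since only one methide can form and only its CH2 terminus is electrophilic; enantioselectivity is needed and rests on the sulfonium group, with the mild carbonate base and low temperature keeping the α-aryloxy ester from racemising.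

Step 8
Reactants: 13 methyl (2S)-4,6-bis(benzyloxy)-2,3-dihydro-1-benzofuran-2-carboxylate
Product: 15 2-[(2S)-4,6-bis(benzyloxy)-2,3-dihydro-1-benzofuran-2-yl]propan-2-ol, via methyl ketone 14 (not isolated)
Conditions: MeMgBr (3 equiv), THF, −40 → 0 °C; aq. NH4Cl
Reagents that add atoms: methylmagnesium bromide, C[Mg]Br
Why: Double Grignard addition to the ester through ketone 14; addition to the α-alkoxy carbonyl groups should outrun enolisation at low temperature, so C2 stays (S) (the CIP order O1 > side-chain carbon > C3 is unchanged), and the tertiary alcohol is in place before any aryl ketone exists.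

Step 9
Reactants: 15 2-[(2S)-4,6-bis(benzyloxy)-2,3-dihydro-1-benzofuran-2-yl]propan-2-ol
Product: 16 2-[(2S)-4,6-bis(benzyloxy)-7-bromo-2,3-dihydro-1-benzofuran-2-yl]propan-2-ol
Conditions: NBS (1.0 equiv), CH2Cl2, −78 → 0 °C, dark
Reagents that add atoms: N-bromosuccinimide, O=C1CCC(=O)N1Br
Why: Electrophilic aromatic bromination of the phloroglucinol triether is expected at C7 (between O1 and the C6 ether) rather than at C5 (between two benzyloxy groups), as in the C8-selective NBS bromination of 5,7-di-O-benzyl flavans; it replaces a Lewis-acid Friedel–Crafts acylation that the free tertiary alcohol and the benzyl ethers would not tolerate.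

Step 10
Reactants: 17 3-(4-methoxyphenyl)propanoic acid
Product: 19 N-methoxy-3-(4-methoxyphenyl)-N-methylpropanamide, via acyl imidazole 18 (not isolated)
Conditions: carbonyldiimidazole (1.1 equiv), CH2Cl2, rt; then MeNHOMe·HCl, rt
Reagents that add atoms: N,O-dimethylhydroxylamine hydrochloride, CNOC.Cl
Why: Weinreb amide formation by carbonyldiimidazole activation to acyl imidazole 18 followed by aminolysis.

Step 11
Reactants: 16 2-[(2S)-4,6-bis(benzyloxy)-7-bromo-2,3-dihydro-1-benzofuran-2-yl]propan-2-ol; 19 N-methoxy-3-(4-methoxyphenyl)-N-methylpropanamide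
Product: 22 1-[(2S)-4,6-bis(benzyloxy)-2-(2-hydroxypropan-2-yl)-2,3-dihydro-1-benzofuran-7-yl]-3-(4-methoxyphenyl)propan-1-one, via C7 aryllithium alkoxide 20 (not isolated), via tetrahedral lithium adduct 21 (not isolated)
Conditions: n-BuLi (2.2 equiv), THF, −78 °C; then 19, −78 → 0 °C; aq. NH4Cl
Reagents that add atoms: none
Why: Bromine–lithium exchange (after deprotonation of the tertiary alcohol by the first equivalent) gives aryllithium 20, which adds to the Weinreb amide to form the chelated tetrahedral adduct 21 that should persist until work-up, so the ketone is released without over-addition and C2 is untouched.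

Step 12
Reactants: 22 1-[(2S)-4,6-bis(benzyloxy)-2-(2-hydroxypropan-2-yl)-2,3-dihydro-1-benzofuran-7-yl]-3-(4-methoxyphenyl)propan-1-one
Product: 23 1-[(2S)-4,6-dihydroxy-2-(2-hydroxypropan-2-yl)-2,3-dihydro-1-benzofuran-7-yl]-3-(4-methoxyphenyl)propan-1-one
Conditions: H2 (1 atm), 10% Pd/C, EtOAc/MeOH, rt; stopped after uptake of two equivalents
Reagents that add atoms: none
Why: Hydrogenolysis of the two benzyl aryl ethers over palladium; the hydrogen-bonded ortho-hydroxy aryl ketone and the non-benzylic O1–C2 bond should not be reduced at one atmosphere and room temperature.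

Step 13
Reactants: 23 1-[(2S)-4,6-dihydroxy-2-(2-hydroxypropan-2-yl)-2,3-dihydro-1-benzofuran-7-yl]-3-(4-methoxyphenyl)propan-1-one
Product: 24 1-[(2S)-4,6-dihydroxy-2-(2-hydroxypropan-2-yl)-5-(3-methylbut-2-en-1-yl)-2,3-dihydro-1-benzofuran-7-yl]-3-(4-methoxyphenyl)propan-1-one (CNP0150199.1)
Conditions: prenyl bromide (1.1 equiv), 10% aq. KOH, 0 °C → rt; AcOH to pH 6
Reagents that add atoms: prenyl bromide (1-bromo-3-methylbut-2-ene), CC(C)=CCBr
Why: C-alkylation of the ambident acylphloroglucinol phenoxide with an allylic bromide in water, where hydrogen bonding to oxygen favours attack through carbon; C5 is the only unsubstituted ring carbon, so the adduct rearomatises there and the regiochemistry is fixed.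

**Compound list**

1 | phloroglucinol (benzene-1,3,5-triol) | Oc1cc(O)cc(O)c1 | starting material
2 | 3,5-bis(benzyloxy)phenol | Oc1cc(OCc2ccccc2)cc(OCc2ccccc2)c1 | intermediate
3 | 3,5-bis(benzyloxy)-2-[(dimethylamino)methyl]phenol | CN(C)Cc1c(O)cc(OCc2ccccc2)cc1OCc1ccccc1 | intermediate
4 | 1-[2,4-bis(benzyloxy)-6-hydroxyphenyl]-N,N,N-trimethylmethanaminium iodide | C[N+](C)(C)Cc1c(O)cc(OCc2ccccc2)cc1OCc1ccccc1.[I-] | intermediate
5 | hexane-2,5-diol (C2-symmetric, one enantiomer; stereochemistry not shown here or in 6, 7, 9, 10 and 12) | CC(O)CCC(C)O | starting material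
6 | hexane-2,5-diyl dimethanesulfonate (C2-symmetric) | CC(OS(C)(=O)=O)CCC(C)OS(C)(=O)=O | intermediate
7 | trans-2,5-dimethylthiolane | CC1CCC(C)S1 | intermediate
8 | methyl bromoacetate | COC(=O)CBr | starting material
9 | trans-1-(2-methoxy-2-oxoethyl)-2,5-dimethylthiolan-1-ium bromide | CC1CCC(C)[S+]1CC(=O)OC.[Br-] | intermediate
10 | trans-2,5-dimethylthiolanium (methoxycarbonyl)methylide | CC1CCC(C)[S+]1[CH-]C(=O)OC | intermediate (not isolated)
11 | 3,5-bis(benzyloxy)-6-methylidenecyclohexa-2,4-dien-1-one (o-quinone methide) | C=C1C(=O)C=C(OCc2ccccc2)C=C1OCc1ccccc1 | intermediate (not isolated)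
12 | 3,5-bis(benzyloxy)-2-[2-(trans-2,5-dimethylthiolan-1-ium-1-yl)-3-methoxy-3-oxopropyl]phenolate (betaine, equilibrating epimers at the sulfonium-bearing carbon) | CC1CCC(C)[S+]1C(C(=O)OC)Cc1c([O-])cc(OCc2ccccc2)cc1OCc1ccccc1 | intermediate (not isolated)
13 | methyl (2S)-4,6-bis(benzyloxy)-2,3-dihydro-1-benzofuran-2-carboxylate | O(Cc1ccccc1)c1cc(OCc2ccccc2)c2c(c1)O[C@H](C(=O)OC)C2 | intermediate
14 | 1-[(2S)-4,6-bis(benzyloxy)-2,3-dihydro-1-benzofuran-2-yl]ethan-1-one | O(Cc1ccccc1)c1cc(OCc2ccccc2)c2c(c1)O[C@H](C(C)=O)C2 | intermediate (not isolated)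
15 | 2-[(2S)-4,6-bis(benzyloxy)-2,3-dihydro-1-benzofuran-2-yl]propan-2-ol | O(Cc1ccccc1)c1cc(OCc2ccccc2)c2c(c1)O[C@H](C(C)(C)O)C2 | intermediate
16 | 2-[(2S)-4,6-bis(benzyloxy)-7-bromo-2,3-dihydro-1-benzofuran-2-yl]propan-2-ol | Brc1c(OCc2ccccc2)cc(OCc2ccccc2)c2c1O[C@H](C(C)(C)O)C2 | intermediate
17 | 3-(4-methoxyphenyl)propanoic acid | COc1ccc(CCC(=O)O)cc1 | starting material
18 | 1-(1H-imidazol-1-yl)-3-(4-methoxyphenyl)propan-1-one | COc1ccc(CCC(=O)n2ccnc2)cc1 | intermediate (not isolated)
19 | N-methoxy-3-(4-methoxyphenyl)-N-methylpropanamide | COc1ccc(CCC(=O)N(C)OC)cc1 | intermediate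
20 | lithium 2-[(2S)-4,6-bis(benzyloxy)-7-lithio-2,3-dihydro-1-benzofuran-2-yl]propan-2-olate | [Li]c1c(OCc2ccccc2)cc(OCc2ccccc2)c2c1O[C@H](C(C)(C)O[Li])C2 | intermediate (not isolated)
21 | dilithium tetrahedral adduct of 20 and 19 (epimers at the new hemiaminal carbon) | COc1ccc(CCC(O[Li])(N(C)OC)c2c(OCc3ccccc3)cc(OCc3ccccc3)c3c2O[C@H](C(C)(C)O[Li])C3)cc1 | intermediate (not isolated)
22 | 1-[(2S)-4,6-bis(benzyloxy)-2-(2-hydroxypropan-2-yl)-2,3-dihydro-1-benzofuran-7-yl]-3-(4-methoxyphenyl)propan-1-one | COc1ccc(CCC(=O)c2c(OCc3ccccc3)cc(OCc3ccccc3)c3c2O[C@H](C(C)(C)O)C3)cc1 | intermediate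
23 | 1-[(2S)-4,6-dihydroxy-2-(2-hydroxypropan-2-yl)-2,3-dihydro-1-benzofuran-7-yl]-3-(4-methoxyphenyl)propan-1-one | COc1ccc(CCC(=O)c2c(O)cc(O)c3c2O[C@H](C(C)(C)O)C3)cc1 | intermediate
24 | 1-[(2S)-4,6-dihydroxy-2-(2-hydroxypropan-2-yl)-5-(3-methylbut-2-en-1-yl)-2,3-dihydro-1-benzofuran-7-yl]-3-(4-methoxyphenyl)propan-1-one | COc1ccc(CCC(=O)c2c(O)c(CC=C(C)C)c(O)c3c2O[C@H](C(C)(C)O)C3)cc1 | target

**Step count**

Total steps: 13. Longest linear sequence: 9 steps (steps 1, 2, 3, 7, 8, 9, 11, 12, 13; the thiolane branch through steps 4, 5, 6 is equally long).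

**Steps most likely to fail**

Step 7 (Proposed new method). The two betaine epimers may cyclise at similar rates, so that the sulfonium group gives poor enantioselectivity; the quinone methide may also be lost to oligomerisation or to a second addition to the betaine. The fallback uses known chemistry and sets out from 4. Dimethyl sulfide and methyl bromoacetate 8 give (2-methoxy-2-oxoethyl)dimethylsulfonium bromide F1. With Cs2CO3 this forms dimethylsulfonium (methoxycarbonyl)methylide F2 in the flask, which adds to quinone methide 11 to give the achiral-sulfonium betaine F3. F3 closes to racemic methyl 4,6-bis(benzyloxy)-2,3-dihydro-1-benzofuran-2-carboxylate F4, the established racemic (4+1) annulation. The enantiomers of F4 are separated by preparative chromatography on a polysaccharide chiral stationary phase, and the (S)-enantiomer re-enters the route as 13.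

Step 13. O-alkylation of the C4 phenoxide and a second, dearomatising alkylation at C5 may compete with the single C-alkylation. The fallback sets out from 23 and replaces direct alkylation by an aromatic Claisen rearrangement. The non-chelated C4 hydroxyl is etherified with 3-chloro-3-methylbut-1-yne (K2CO3, KI, catalytic CuI, acetone) to give 1-[(2S)-6-hydroxy-2-(2-hydroxypropan-2-yl)-4-[(2-methylbut-3-yn-2-yl)oxy]-2,3-dihydro-1-benzofuran-7-yl]-3-(4-methoxyphenyl)propan-1-one F5. Semihydrogenation (H2, Pd/CaCO3 poisoned with Pb(OAc)2, quinoline) gives the 1,1-dimethylallyl ether 1-[(2S)-6-hydroxy-2-(2-hydroxypropan-2-yl)-4-[(2-methylbut-3-en-2-yl)oxy]-2,3-dihydro-1-benzofuran-7-yl]-3-(4-methoxyphenyl)propan-1-one F6. Warming F6 in toluene should bring about the [3,3] shift to C5, the only free ortho position, and tautomerisation then gives 24.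

Step 11. The hindered aryllithium may be quenched by enolisation of the Weinreb amide, or may rearrange by proton transfer from a neighbouring benzyl ether before it adds. The fallback sets out from 16 and uses a more electrophilic partner followed by oxidation. Aryllithium 20, generated as before, is trapped at −78 °C with commercial 3-(4-methoxyphenyl)propanal to give 1-[(2S)-4,6-bis(benzyloxy)-2-(2-hydroxypropan-2-yl)-2,3-dihydro-1-benzofuran-7-yl]-3-(4-methoxyphenyl)propan-1-ol F7 as a mixture of carbinol epimers. Dess–Martin periodinane in CH2Cl2 oxidises the secondary benzylic alcohol, leaving the tertiary alcohol untouched, and the route is rejoined at 22.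

Further compounds
F1 | step 7 | (2-methoxy-2-oxoethyl)dimethylsulfonium bromide | C[S+](C)CC(=O)OC.[Br-]
F2 | step 7 | dimethylsulfonium (methoxycarbonyl)methylide | C[S+](C)[CH-]C(=O)OC
F3 | step 7 | 3,5-bis(benzyloxy)-2-[2-(dimethylsulfonio)-3-methoxy-3-oxopropyl]phenolate (racemic betaine) | C[S+](C)C(C(=O)OC)Cc1c([O-])cc(OCc2ccccc2)cc1OCc1ccccc1
F4 | step 7 | racemic methyl 4,6-bis(benzyloxy)-2,3-dihydro-1-benzofuran-2-carboxylate | COC(=O)C1Cc2c(OCc3ccccc3)cc(OCc3ccccc3)cc2O1
F5 | step 13 | 1-[(2S)-6-hydroxy-2-(2-hydroxypropan-2-yl)-4-[(2-methylbut-3-yn-2-yl)oxy]-2,3-dihydro-1-benzofuran-7-yl]-3-(4-methoxyphenyl)propan-1-one | COc1ccc(CCC(=O)c2c(O)cc(OC(C)(C)C#C)c3c2O[C@H](C(C)(C)O)C3)cc1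
F6 | step 13 | 1-[(2S)-6-hydroxy-2-(2-hydroxypropan-2-yl)-4-[(2-methylbut-3-en-2-yl)oxy]-2,3-dihydro-1-benzofuran-7-yl]-3-(4-methoxyphenyl)propan-1-one | COc1ccc(CCC(=O)c2c(O)cc(OC(C)(C)C=C)c3c2O[C@H](C(C)(C)O)C3)cc1
F7 | step 11 | 1-[(2S)-4,6-bis(benzyloxy)-2-(2-hydroxypropan-2-yl)-2,3-dihydro-1-benzofuran-7-yl]-3-(4-methoxyphenyl)propan-1-ol | COc1ccc(CCC(O)c2c(OCc3ccccc3)cc(OCc3ccccc3)c3c2O[C@H](C(C)(C)O)C3)cc1
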